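**Assumptions**

- The target SMILES assigns no configuration to the C2'–C8'' axis, so the biaryl is made without axial control and no stereogenic element has to be set.
- Apigenin and 4',5,7-tri-O-methylapigenin are taken as catalogue compounds.

## Structural features

The target is a dimer of apigenin (5,7,4'-trihydroxyflavone): two 2-aryl-4H-chromen-4-ones, each with a phloroglucinol-type ring A, a pyranone ring C and a 4-hydroxyphenyl ring B. Unit 1 carries unprimed locants (rings A and C) and single primes (ring B); unit 2 carries double primes (rings A and C) and triple primes (ring B). The units are joined by one biaryl bond between C2' of ring B of unit 1 (ortho to C1', which bears the chromone, and meta to the 4'-hydroxyl) and C8'' of ring A of unit 2 (between C7''–OH and the ring oxygen O1''). There is no stereocentre; the only stereochemical element is the unassigned, tri-ortho-substituted axis. Fragile features are the six phenols (oxidation), the pyranones (ring opening in hot alkali) and the 8-aryl-5-hydroxychromone, which can isomerise to the 6-aryl isomer in hot strong acid (Wessely–Moser rearrangement). The real difficulty is the hindered inter-unit bond: it sits at a ring B carbon meta to the phenol, which phenol oxidative coupling (ortho/para) cannot reach, and ring A of unit 2 must react at C8'' and not at C6''. The key step exploits that C2' is the β-carbon of the cyclohexa-2,5-dienone formed when ring B is dearomatised at C1' (C4'=O, C1' sp3 with OH), while C8''–H is the most nucleophilic CH of a 5,7-dimethoxyflavone. In one sentence: the C2'–C8'' bond is formed by Friedel–Crafts conjugate addition of the unfunctionalised C8–H of one flavone to the dearomatised ring B of the other, which then re-aromatises by loss of water.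

## Logic of the disconnections

**8 ⇒ 6 (through 7).** Bonds cut: three O–CH3 bonds (O5'', O7'', O4''') and two O–acetyl bonds (O5, O7). The masks are chosen for their electronic effect one step earlier: methyl ethers keep ring A of unit 2 electron-rich, acetates make ring A of unit 1 electron-poor. There is no skeletal gain, but 6 has only one free phenol. The forward step must cleave aryl methyl ethers without opening ring C of unit 2, so that the aryl group stays at C8''.

**6 ⇒ 3 + 4 (through 5).** Bond cut: C2'–C8'', after formal addition of water across C1'–C2' of ring B. This turns ring B of 6 into the cross-conjugated dienone of 3, in which C2' is an electrophilic β-carbon, and leaves 4 with a plain C8–H. The gain is the largest in the route: a hindered biflavone falls into two monomeric flavones, neither carrying halogen, boron or metal at the bond site. The forward step demands 1,4-addition at C2' (not substitution at C3' by loss of the C1' oxygen), reaction of 4 at C8 (not C6), ring A of 3 staying silent as a nucleophile, and dehydration of 5 to the arene.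

**3 ⇒ 2.** Bonds cut: the two acetyl–O bonds at O5 and O7. Ring A of 2 is a phloroglucinol-type nucleophile that could add to the dienone of a second molecule; as the diacetate it is switched off. The forward step must acylate the two phenols and leave the tertiary C1' hydroxyl and the dienone untouched.

**2 ⇒ 1.** Bond cut: C1'–OH, with two electrons returned to ring B. The dienone is the oxidised, hydrated form of the 4'-hydroxyphenyl ring, so 2 comes from 1 by oxidative dearomatisation with water as the oxygen source. The forward step demands oxidation at the 4'-phenol and not at ring A, and capture by water at C1' (para). Compounds 1 and 4 are starting materials.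

## Other disconnections considered

**Alternative 1:** (the first to come to mind) Cut: the same C2'–C8'' bond, with both carbons pre-functionalised. Forward key step: Suzuki–Miyaura coupling of 8-iodo-4',5,7-tri-O-methylapigenin A1 with 2'-(pinacolatoboryl)-4',5,7-tri-O-methylapigenin A2 to the target's hexa-O-methyl derivative A3, then sixfold demethylation. Grounds for preferring the chosen plan:
- Both bond carbons need prior functionalisation.
- A2 cannot be derived from a catalogue flavone; it must be raised from a 2-halo-4-methoxybenzoic acid by O-acylation, Baker–Venkataraman shift, cyclodehydration and borylation.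
- The coupling joins a di-ortho-substituted iodide to an ortho-substituted boronate that is prone to protodeboronation, through a crowded reductive elimination.
- The route would need roughly twice as many steps.

**Alternative 2:** Cut: both bonds at ring B (C1'–C2 and C2'–C8'') in one aryne operation. Forward key step: 4-methoxy-2-(trimethylsilyl)phenyl triflate A4 with CsF gives 4-methoxybenzyne A5; 2,4,6-trimethoxyphenylmagnesium bromide A6 adds to it, and the biarylmagnesium is trapped with CO2 to give 4-methoxy-2-(2,4,6-trimethoxyphenyl)benzoic acid A7. Both pyranones would then be built. Grounds for preferring the chosen plan: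
- The methoxy group of A5 is one carbon removed from the nearer aryne carbon, so it gives little inductive or distortion bias. The regioisomeric 5-methoxy-2-(2,4,6-trimethoxyphenyl)benzoic acid A8 is expected in comparable amount.
- A directing group would have to sit at C3' or C6', where the target has hydrogen.
- The symmetric trioxygenated ring of A7 must afterwards be acylated and closed through the oxygen next to the biaryl bond, not the less hindered ortho oxygen. The C8''/C6'' problem returns, with sterics favouring the wrong isomer.

**Alternative 3:** Cut: C1'–C6' and C2'–C3' of ring B, which is built by cycloaddition. Forward key step: A1 is converted by Sonogashira coupling into methyl 3-[5,7-dimethoxy-2-(4-methoxyphenyl)-4-oxo-4H-chromen-8-yl]prop-2-ynoate A9. Diels–Alder reaction with 1-methoxy-3-(trimethylsilyloxy)buta-1,3-diene, loss of methanol and desilylation would give methyl 2-[5,7-dimethoxy-2-(4-methoxyphenyl)-4-oxo-4H-chromen-8-yl]-4-hydroxybenzoate A10. The orientation is right: the nucleophilic diene terminus bonds to the aryl-bearing alkyne carbon, so the hydroxyl ends up para to the ester. Unit 1 would then be completed by esterification, Baker–Venkataraman shift and cyclodehydration. Grounds for preferring the chosen plan: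
- The β-carbon of A9 carries a di-ortho-substituted, electron-rich aryl group that lowers the dienophile reactivity and shields the carbon that must bond.
- A1 is needed anyway, so pre-functionalisation is not avoided.
- Four more steps raise ring C on a hindered benzoate, for about ten steps against four.

Key step: step 3

## Route

**Step 1**
Reactants: 1 apigenin
Product: 2 protoapigenone
Conditions: PhI(OCOCF3)2 (2 equiv), MeCN/H2O 9:1, high dilution, rt → 70 °C
Reagents that add atoms: water, O
Why: Oxidative dearomatisation of a para-substituted phenol to a para-quinol by a trivalent iodine reagent: the 4'-phenol exchanges onto iodine, iodobenzene leaves, and water is captured at the para carbon C1'. The ring A phenols sit on a ring deactivated by the conjugated pyranone carbonyl, so the 4'-phenol should be oxidised first; C1' is not stereogenic because its two dienone arms are identical.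

**Step 2**
Reactants: 2 protoapigenone
Product: 3 5,7-di-O-acetylprotoapigenone
Conditions: Ac2O (6 equiv), pyridine, 0 °C → rt
Reagents that add atoms: acetic anhydride, CC(=O)OC(C)=O
Why: O-Acetylation of phenols (nucleophilic acyl substitution); the tertiary, doubly allylic C1' hydroxyl next to the chromenyl group is too hindered to be acylated without an acyl-transfer catalyst. The acetoxy groups turn ring A from a strong into a weak π-nucleophile, which step 3 needs.

**Step 3**
Reactants: 3 5,7-di-O-acetylprotoapigenone; 4 4',5,7-tri-O-methylapigenin
Product: 6 5,7-di-O-acetyl-5'',7'',4'''-tri-O-methyl derivative of the target, via Michael adduct 5 (not isolated)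
Conditions: 4 (2.5 equiv), CF3SO3H (15 mol %), (CF3)2CHOH/CH2Cl2 1:1, slow addition of 3 at 0 °C, rt, then 45 °C
Reagents that add atoms: none
Why: The acid, kept below the amount of 4 so that the basic pyranone carbonyl of 4 stays largely unprotonated, activates the dienone carbonyl of 3 to a 4-hydroxypentadienyl cation whose termini are the enantiotopic carbons C2' and C6'; C8 of 4 attacks one of them in a Friedel–Crafts conjugate (Michael) addition to give 5, enolisation of 5 toward C3' makes a cyclohexadienol that is formally the hydrate of an arene, and acid-catalysed loss of the C1' hydroxyl with the C2' proton restores ring B with the new aryl group ortho to C1' and meta to O4'. The closest known reaction type is the acid-catalysed conjugate arylation of 4-substituted 4-hydroxycyclohexa-2,5-dienones (para-quinols) by electron-rich arenes such as indoles, naphthols and alkoxybenzenes, followed by dehydrative re-aromatisation to meta-arylated phenols. No ring is closed and no stereocentre survives: C1' and C2' of 5 form without control and both become sp2 on aromatisation, and the new axis forms without control because the target assigns none. Attack at the β-carbon C2' and not at C3' is secured because the C1' hydroxyl is a poor leaving group and the electron-poor chromen-2-yl substituent disfavours the 4-oxocyclohexadienyl cation through which substitution next to oxygen would run. On the nucleophile, C8 of 4 is para to the 5-methoxy group, whereas C6 is para to the ring oxygen, whose lone pair is tied up in the vinylogous ester of ring C, and is flanked by two methoxy groups. Cross-reaction over self-reaction is secured by the two acetoxy groups, which make ring A of 3 and of unit 1 in 6 far weaker nucleophiles than ring A of 4, and by keeping 3 at low concentration against an excess of 4. The hindered bond is made as an sp2–sp3 bond on the open face of a dienone, and the strain of the tri-ortho-substituted biaryl is paid for by the aromatisation, which also makes the step irreversible.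

**Step 4**
Reactants: 6 5,7-di-O-acetyl-5'',7'',4'''-tri-O-methyl derivative of the target
Product: 8 target, via the target's 5,7-di-O-acetate 7 (not isolated)
Conditions: BBr3 (10 equiv), CH2Cl2, −78 °C → rt; then MeOH, 0 → 50 °C
Reagents that add atoms: none
Why: Lewis-acid cleavage of aryl methyl ethers by BBr3 (bromide attacks the methyl group of the O–B complex in an SN2 reaction) gives the aryl borates of 7; the methanol quench frees the phenols and generates HBr, which catalyses transesterification of the two aryl acetates to methyl acetate. Any acetate already cleaved by BBr3 ends as the same methyl acetate, and the anhydrous, low-temperature conditions should avoid the hydrolytic ring opening behind the Wessely–Moser rearrangement.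

## Compound list

1 | apigenin (5,7-dihydroxy-2-(4-hydroxyphenyl)-4H-chromen-4-one) | O=c1cc(-c2ccc(O)cc2)oc2cc(O)cc(O)c12 | starting material
2 | protoapigenone (5,7-dihydroxy-2-(1-hydroxy-4-oxocyclohexa-2,5-dien-1-yl)-4H-chromen-4-one) | O=C1C=CC(O)(c2cc(=O)c3c(O)cc(O)cc3o2)C=C1 | intermediate
3 | 5,7-di-O-acetylprotoapigenone (2-(1-hydroxy-4-oxocyclohexa-2,5-dien-1-yl)-4-oxo-4H-chromene-5,7-diyl diacetate) | CC(=O)Oc1cc(OC(C)=O)c2c(=O)cc(C3(O)C=CC(=O)C=C3)oc2c1 | intermediate
4 | 4',5,7-tri-O-methylapigenin (5,7-dimethoxy-2-(4-methoxyphenyl)-4H-chromen-4-one) | COc1ccc(-c2cc(=O)c3c(OC)cc(OC)cc3o2)cc1 | starting material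
5 | Michael adduct, 8-[2-(5,7-diacetoxy-4-oxo-4H-chromen-2-yl)-2-hydroxy-5-oxocyclohex-3-en-1-yl]-5,7-dimethoxy-2-(4-methoxyphenyl)-4H-chromen-4-one (racemic mixture of diastereomers, configuration not controlled) | COc1ccc(-c2cc(=O)c3c(OC)cc(OC)c(C4CC(=O)C=CC4(O)c4cc(=O)c5c(OC(C)=O)cc(OC(C)=O)cc5o4)c3o2)cc1 | intermediate (not isolated)
6 | 8-[2-(5,7-diacetoxy-4-oxo-4H-chromen-2-yl)-5-hydroxyphenyl]-5,7-dimethoxy-2-(4-methoxyphenyl)-4H-chromen-4-one | COc1ccc(-c2cc(=O)c3c(OC)cc(OC)c(-c4cc(O)ccc4-c4cc(=O)c5c(OC(C)=O)cc(OC(C)=O)cc5o4)c3o2)cc1 | intermediate
7 | 8-[2-(5,7-diacetoxy-4-oxo-4H-chromen-2-yl)-5-hydroxyphenyl]-5,7-dihydroxy-2-(4-hydroxyphenyl)-4H-chromen-4-one | Oc1ccc(-c2cc(=O)c3c(O)cc(O)c(-c4cc(O)ccc4-c4cc(=O)c5c(OC(C)=O)cc(OC(C)=O)cc5o4)c3o2)cc1 | intermediate (not isolated)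
8 | target | O=c1cc(-c2ccc(O)cc2-c2c(O)cc(O)c3c(=O)cc(-c4ccc(O)cc4)oc23)oc2cc(O)cc(O)c12 | target

## Step count and risk

Total step count: 4. Longest linear sequence: 4 steps (1 → 2 → 3 → 6 → 8); 4 enters at step 3.

**Step 3 (key step).** Three things are most likely to go wrong:
- The conjugate addition may stall, because the basic pyranone carbonyl of 4 ties up the acid and lowers the nucleophilicity of its ring A.
- Ionisation of the C1'–O bond may compete, with attack of the arene next to the ring B oxygen or a dienone–phenol shift.
- The reaction may stop at the adduct stage, without dehydration.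

The fallback gives up the dearomatisation logic and makes the same bond by cross-coupling of two functionalised carbons; it sets out from 4 and comes back to the route at 8. Iodination of 4 (N-iodosuccinimide, CF3CO2H, MeCN) at C8 should give 8-iodo-4',5,7-tri-O-methylapigenin F1 (the same compound as A1). Suzuki–Miyaura coupling of F1 with commercial (2-formyl-5-methoxyphenyl)boronic acid (Pd(OAc)2, SPhos, K3PO4, toluene/H2O, 90 °C) should give 2-[5,7-dimethoxy-2-(4-methoxyphenyl)-4-oxo-4H-chromen-8-yl]-4-methoxybenzaldehyde F2. Claisen–Schmidt condensation of F2 with commercial 2'-hydroxy-4',6'-dimethoxyacetophenone (KOH, EtOH, rt) should give the 2'-hydroxychalcone F3. Oxidative cyclisation (I2 cat., DMSO, 130 °C) should give the target's hexa-O-methyl derivative F4 (the same compound as A3). Demethylation of F4 with BBr3 under the conditions of step 4 should give 8.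

**Step 1.** The most likely failure is over-oxidation and intermolecular capture of the oxidised ring B by the electron-rich ring A of a second molecule, with poor mass balance. The fallback replaces the two-electron iodine oxidant by singlet oxygen; it sets out from 1 and comes back at 2. Dye-sensitised photo-oxygenation of the 4'-phenolate of 1 (O2, rose bengal, visible light, K2CO3, MeOH, 0 °C) should add oxygen at the para carbon C1' to give protoapigenone 1'-hydroperoxide F5, which is reduced in the same flask with dimethyl sulfide to 2.

**Step 4.** The most likely failures are incomplete cleavage of the hindered 7''-methyl ether next to the biaryl bond, and acid-promoted opening and reclosure of ring C of unit 2 during long exposure, moving the aryl group from C8'' to C6''. The fallback changes the protecting groups of the nucleophile so that no ether has to be cleaved by a Lewis acid; it sets out from 1 and 3 and comes back at 7. Benzylation of 1 (NaH, benzyl bromide, DMF, 60 °C) should give 4',5,7-tri-O-benzylapigenin F6. F6 is used in place of 4 under the conditions of step 3, with the acid held well below the amount of F6, to give the target's 5,7-di-O-acetyl-5'',7'',4'''-tri-O-benzyl derivative F7. Hydrogenolysis of F7 (H2, Pd/C, EtOAc/THF, rt) gives 7, and acid methanolysis (HCl cat., MeOH, 40 °C) gives 8.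

## Further compounds

F1 | step 3 | 8-iodo-4',5,7-tri-O-methylapigenin | COc1ccc(-c2cc(=O)c3c(OC)cc(OC)c(I)c3o2)cc1
F2 | step 3 | 2-[5,7-dimethoxy-2-(4-methoxyphenyl)-4-oxo-4H-chromen-8-yl]-4-methoxybenzaldehyde | COc1ccc(C=O)c(-c2c(OC)cc(OC)c3c(=O)cc(-c4ccc(OC)cc4)oc23)c1
F3 | step 3 | (E)-3-{2-[5,7-dimethoxy-2-(4-methoxyphenyl)-4-oxo-4H-chromen-8-yl]-4-methoxyphenyl}-1-(2-hydroxy-4,6-dimethoxyphenyl)prop-2-en-1-one | COc1ccc(/C=C/C(=O)c2c(O)cc(OC)cc2OC)c(-c2c(OC)cc(OC)c3c(=O)cc(-c4ccc(OC)cc4)oc23)c1
F4 | step 3 | hexa-O-methyl derivative of the target | COc1ccc(-c2cc(=O)c3c(OC)cc(OC)c(-c4cc(OC)ccc4-c4cc(=O)c5c(OC)cc(OC)cc5o4)c3o2)cc1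
F5 | step 1 | protoapigenone 1'-hydroperoxide (2-(1-hydroperoxy-4-oxocyclohexa-2,5-dien-1-yl)-5,7-dihydroxy-4H-chromen-4-one) | O=C1C=CC(OO)(c2cc(=O)c3c(O)cc(O)cc3o2)C=C1
F6 | step 4 | 4',5,7-tri-O-benzylapigenin | O=c1cc(-c2ccc(OCc3ccccc3)cc2)oc2cc(OCc3ccccc3)cc(OCc3ccccc3)c12
F7 | step 4 | 5,7-di-O-acetyl-5'',7'',4'''-tri-O-benzyl derivative of the target | CC(=O)Oc1cc(OC(C)=O)c2c(=O)cc(-c3ccc(O)cc3-c3c(OCc4ccccc4)cc(OCc4ccccc4)c4c(=O)cc(-c5ccc(OCc6ccccc6)cc5)oc34)oc2c1
A1 | alternative 1 | 8-iodo-4',5,7-tri-O-methylapigenin | COc1ccc(-c2cc(=O)c3c(OC)cc(OC)c(I)c3o2)cc1
A2 | alternative 1 | 2'-(pinacolatoboryl)-4',5,7-tri-O-methylapigenin | COc1ccc(-c2cc(=O)c3c(OC)cc(OC)cc3o2)c(B2OC(C)(C)C(C)(C)O2)c1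
A3 | alternative 1 | hexa-O-methyl derivative of the target | COc1ccc(-c2cc(=O)c3c(OC)cc(OC)c(-c4cc(OC)ccc4-c4cc(=O)c5c(OC)cc(OC)cc5o4)c3o2)cc1
A4 | alternative 2 | 4-methoxy-2-(trimethylsilyl)phenyl trifluoromethanesulfonate | COc1ccc(OS(=O)(=O)C(F)(F)F)c([Si](C)(C)C)c1
A5 | alternative 2 | 4-methoxybenzyne | COC1=CC#CC=C1
A6 | alternative 2 | 2,4,6-trimethoxyphenylmagnesium bromide | COc1cc(OC)c([Mg]Br)c(OC)c1
A7 | alternative 2 | 4-methoxy-2-(2,4,6-trimethoxyphenyl)benzoic acid | COc1ccc(C(=O)O)c(-c2c(OC)cc(OC)cc2OC)c1
A8 | alternative 2 | 5-methoxy-2-(2,4,6-trimethoxyphenyl)benzoic acid | COc1ccc(-c2c(OC)cc(OC)cc2OC)c(C(=O)O)c1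
A9 | alternative 3 | methyl 3-[5,7-dimethoxy-2-(4-methoxyphenyl)-4-oxo-4H-chromen-8-yl]prop-2-ynoate | COC(=O)C#Cc1c(OC)cc(OC)c2c(=O)cc(-c3ccc(OC)cc3)oc12
A10 | alternative 3 | methyl 2-[5,7-dimethoxy-2-(4-methoxyphenyl)-4-oxo-4H-chromen-8-yl]-4-hydroxybenzoate | COC(=O)c1ccc(O)cc1-c1c(OC)cc(OC)c2c(=O)cc(-c3ccc(OC)cc3)oc12
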